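The easy step is a subtraction on two earlier runs, cedar and maple, in which solid D is stirred and L is added in portions, and G is read with its crystals X counted in.

the same everywhere: D 0.20 M

| run | L | remark | time |
|---|---|---|---|
| cedar | 1.3 equiv (in portions, 2) | run made earlier; portions every 2.5 h |  |
| maple | 2 equiv (in portions, 2) | run made earlier; portions every 2.5 h |  |
| north | 0.900 equiv (in portions, 2) | the portions of L follow each other after 2.5 h, the first at the start | 20 h |
| south-west | 0.900 equiv (in portions, 2) | the portions of L follow each other after 5.0 h, the first at the start | 20 h |
| east | 0.900 equiv (in portions, 2) | the portions of L follow each other after 10 h, the first at the start | 20 h |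
| west | 0.900 equiv (in portions, 2) | the portions of L follow each other after 20 h, the first at the start | 20 h |

| cedar: time / h | cedar: G / % | maple: time / h | maple: G / % |
|---|---|---|---|
| 1.33 | 1 | 1.33 | 4 |
| 4.00 | 7 | 4.00 | 4 |
| 8.00 | 9 | 8.00 | 10 |
| 12.0 | 17 | 12.0 | 14 |
| 15.0 | 18 | 15.0 | 17 |

(standard deviation of a reading: 1.5 percentage points)

- a species is counted by the D in it: one Z or E counts as two
- amounts and yields of G count X too
- given per volume of solution although it is solid: D, X
- steps under discussion: D <-> J; D + G -> E; L -> Q; 2 J -> Z; X <-> G; J + L -> G
- at the start none of D is in solution
- the concentration of G that is asked is that of its free form alone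
- "hardly changes" means that all values lie within two and a half points (for a concentration: within two and a half percent of the largest)
- a step back or a flat step of under half a percent of the largest counts as no turn

- [G] (only what is free in solution) at the end for north, south-west, east, west, in this order
- how the row runs (rises, then falls / hardly changes / falls all the way / falls, then rises / rises all the way)

Between 4.00 h and 15.0 h, cedar gains 11 percentage points of the charged D and maple 13 points. Pooled per hour and multiplied by the 0.20 M of D charged, these gains read 0.00218 M/h. Call this the feed, the rate at which G grows, free and crystalline together. Over 20 h the feed comes to 0.0436 M of G in both forms.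

Two chemists read this differently. The first made the forecast: free G of 0.04 M, 0.04 M, 0.04 M and 0.04 M, so that the row hardly changes. Cedar with 1.3 equiv of L and maple with 2 equiv read 18% and 17% of G at 15.0 h, and in the forecast's words the "timing of the second portion therefore hardly matters".

The second chemist is me. The readings count X, so I take 0.0436 M as an estimate of free G and X together, and give no figure for free G by itself. I also expect the spacing to show at the end of the row. The west flask spends its 20 h on a first portion of 0.0900 M of L, and the estimated 0.0436 M of G is about half of that. I expect thinner L there, more J waiting, and a row that falls.

The flasks end at 0.00789 M, 0.00789 M, 0.00790 M and 0.00727 M, so the row falls all the way.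

    D ⇌ J, rate k1*(cs1 - [J]) while solid is left; crystals form when [J] > cs1 (solubility = 0.0690 M, k = 7.10 × 10⁻⁴ /min)
    D + G → E (k = 0.00600 /M/min)
    L → Q (k = 1.60 × 10⁻⁴ /min)
    2 J → Z (k = 0.800 /M/min)
    X ⇌ G, rate k5*(cs5 - [G]) while solid is left; crystals form when [G] > cs5 (solubility = 3.40 mM, k = 0.00920 /min)
    J + L → G (k = 0.880 /M/min)

The largest single effect on free G in the north flask is the ceiling on dissolved G: the north flask without that ceiling ends at 0.0357 M instead of 0.00789 M, close to the forecast's 0.04 M. Put 0.0436 M back as free G and the crystal step drains 0.0222 M/h, ten times the feed, so go round once more. Assume a quasi-steady state (north makes dissolved G 1.00 times as fast as it uses it at 20.0 h): if crystals take the feed, free G stands above the ceiling of 3.4 mM by the feed divided by 0.0092 /min, which gives 0.00735 M, while north holds 0.00789 M and west 0.00727 M.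

(The runs are simulated with made-up constants; noise was put on by code.)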